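(The numbers of this flask were set for the occasion.)

At the charge of the ochre flask, starting material goes with partner to intermediate A 21 times faster than it falls alone to side product, but that lead shrinks as partner drains, since the side path takes no partner.

the same everywhere: starting material 0.10 M; time 2.5 min

|  | partner |
|---|---|
| ochre | 0.120 M |
| green | 0.200 M |
| violet | 0.250 M |
| grey | 0.400 M |

- share of target in all that became target or side product for ochre, green, violet, grey, in this order
- how that number moves from the first to the last of them (rises, then falls / falls all the way / rises all the way / falls, then rises / hardly changes)

- "hardly changes" means that all values lie within two and a half points (for a concentration: within two and a half percent of the largest)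
- run time (ochre): 2.5 min

    starting material + partner → intermediate A (k1 = 0.15 /M/s)
    starting material → side product (k2 = 8.6 × 10⁻⁴ /s)
    intermediate A → intermediate B (k3 = 0.0026 /s)
    intermediate B → intermediate C (k4 = 0.021 /s)
    intermediate C ⇌ intermediate D (K5 = 1.4, k5 = 0.040 /s)
    partner + intermediate D → target (k6 = 0.18 /M/s)
    intermediate D → decomposed reagent (k7 = 8.5 × 10⁻⁴ /s)

So how much side product do you get? At any moment the two paths use starting material in the ratio of c(partner) to a fixed concentration, the constant of the side path over that of capture, which I call the crossover concentration: 5.73 mM. The ratio c(partner)/σ is the selectivity factor. Each bit of partner spent on capture therefore brings σ/c(partner) of side product, and summed over the run, side product is about σ times the logarithm of partner charged over partner not captured. The second-order law for capture, reckoned without the side path, gives partner not captured, and side product comes to 5.93 mM in ochre, 3.66 mM in green, 2.85 mM in violet and 1.65 mM in grey.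

That amount is the bar: the share stands above even only where target exceeds it. Can target reach it? Intermediate A must pass through intermediate B, then intermediate C, which equilibrates with intermediate D, and D meets partner to give target. The step from A to B is the rate-limiting step, with a half-life of 4.44 min, longer than the run of 2.5 min. Even intermediate A present from the first moment keeps 67.7% at the stop, so target stays small and the contest with the bar is real.

Which way does it move? The last step is pseudo-first-order in D, with 1.30 /min at the ochre charge and 4.32 /min at the grey one. The bar falls as target's way opens, so I commit to a share that rises all the way, though not to a row.

The forecast says 24%, 56%, 70%, 87%, rises all the way: "More partner speeds capture and suppresses the side path".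

The flasks give 24.4%, 56.4%, 69.5%, 86.2%: rises all the way.

Ochre at 2.50 min holds side product at 5.62% of the starting material charged, which is 5.62 mM, less than my 5.93 mM. Partner not captured in ochre, the partner left plus the one partner each target took, is 45.2 mM, and σ gives 5.59 mM. In grey, partner left plus target is 302 mM, so σ gives 1.62 mM, and the grey flask holds 1.62 mM of side product.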